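The runs were generated by integration from invented constants, noise included.

**Slow drain.** What I watched was how slowly the complex with three exchanged drained once it had peaked, and one question about amber concerns that tail.

| setting | north | south | south-east | red | amber | grey |
|---|---|---|---|---|---|---|
| starting complex | 0.10 M | 0.10 M | 0.10 M | 0.10 M | 0.10 M | 0.10 M |
| incoming ligand | 1.3 equiv | 2.3 equiv | 3.8 equiv | 1.50 equiv | 4.00 equiv | 2.50 equiv |
| remark | run made earlier | run made earlier | run made earlier |  |  |  |
| time |  |  |  | 40 h | 40 h | 40 h |

| run | time / h | complex with three exchanged / % | complex with two exchanged / % |
|---|---|---|---|
| north | 2.50 | 3.2 | 7.9 |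
| north | 4.00 | 5.7 | 10.9 |
| north | 8.00 | 15.1 | 12.8 |
| north | 15.0 | 18.6 | 13.9 |
| north | 30.0 | 19.7 | 13.1 |
| south | 2.50 | 11.4 | 9.9 |
| south | 4.00 | 14.3 | 12.4 |
| south | 8.00 | 26.7 | 13.1 |
| south | 15.0 | 26.2 | 8.6 |
| south | 30.0 | 24.7 | 9.1 |
| south-east | 6.00 | 26.9 | 8.7 |
| south-east | 12.0 | 21.5 | 5.8 |
| south-east | 15.0 | 20.7 | 3.5 |
| south-east | 25.0 | 14.5 | 1.5 |
| south-east | 30.0 | 12.1 | 3.4 |

(standard deviation of a reading: 1 percentage point)

* which of these holds the largest part of the starting complex at the end of red (complex with four exchanged / complex with two exchanged / complex with one exchanged / starting complex / complex with three exchanged)
* which of these holds the largest part of the starting complex at the end of amber (complex with four exchanged / complex with two exchanged / complex with one exchanged / starting complex / complex with three exchanged)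
* which of these holds the largest part of the starting complex at the end of grey (complex with four exchanged / complex with two exchanged / complex with one exchanged / starting complex / complex with three exchanged)
* how much complex with three exchanged is there at the end of amber, in percent of the starting complex charged



**Fall constant.** South-east, the run nearest to amber in incoming ligand, gave me one quantity: the fall constant of the complex with three exchanged, the logarithm of the ratio of two late readings divided by the hours between them, read as if the loss were pseudo-first-order. From 12.0 h to 30.0 h it came to 0.0319 /h, as a reading with its scatter.

**The bracket.** For the top of my bracket I took a flat tail, which would leave 12.1%, the last south-east reading, from a flask that holds less incoming ligand than amber. For the low end I took that last reading two standard deviations low and ran on the fall between the last two south-east readings, 0.0362 /h, which is faster than the fall constant, and reached 7.03%. Between these, running the fall constant on to 40 h gave my own estimate of 8.79%, which is no bound, as it assumes that the fall holds steady.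

**The forecast.** It named starting complex for red, complex with four exchanged for amber and complex with four exchanged for grey, and put amber's complex with three exchanged at 8%, “allowing for some tailing as ligand depletes”, which lies inside my bracket.

**Amber's number.** Amber gave 7.82%, below the top of my bracket, above its low end, and below my estimate. Moving that answer by 5 points took 3.64 equiv or 4.53 equiv of incoming ligand, with the time held.

    starting complex + incoming ligand → leaving ligand + complex with one exchanged (k = 0.910 /M/h)
    complex with one exchanged + incoming ligand → leaving ligand + complex with two exchanged (k = 6.00 /M/h)
    complex with two exchanged + incoming ligand → leaving ligand + complex with three exchanged (k = 3.90 /M/h)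
    complex with three exchanged + incoming ligand → leaving ligand + complex with four exchanged (k = 1.40 /M/h)
    starting complex + complex with one exchanged → side product (k = 0.240 /M/h)

**Run backwards.** I ran the fall constant back from 7.82% at 40 h to 25 h and obtained 12.6%; the same amber flask, read at 25 h, holds 12.0%.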